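Remark on the chemistry: compound 7 is written as the hydrogen-bonded enol of its 2-methoxy-1,3-diketone. The keto tautomer is in equilibrium with it and both should enter step 3 alike. The methoxy-bearing carbon of 8 and 9 is enolizable, so no configuration is assigned there. Flavone numbering is used for 10 to 13, chain numbering (ester carbon = C1) for 8.

## Analysis of the target

Compound 13 is 3,5,6,7,8,2',4'-heptamethoxyflavone (C22H24O9), a 2-aryl-4H-chromen-4-one. Ring A carries methoxy groups on all four free carbons (C5 to C8), ring C carries one at C3 beside the C4 carbonyl, and ring B is a 2,4-dimethoxyphenyl group on C2. There is no stereocenter, and rotation about C2–C1' should be free enough that no atropisomerism needs control. The sensitive points are the γ-pyranone (C2 accepts alkoxide with ring opening), the 5-methoxy group peri to the carbonyl (the first ether lost to Lewis acids or nucleophilic demethylation), and the two electron-rich benzene rings. The difficulty is ring A: all six carbons are substituted, four adjacent ones by oxygen, and the seven O-methyl groups are chemically alike, so every oxygen must arrive at its carbon by construction. Ring B adds a second problem, because electrophilic chemistry meant for ring A must outrun substitution at C3' and C5'. The plan rests on one observation: without the oxygens at C6 and C8, atoms C8a, C5 and C7 carry oxygen in strict alternation and C4a carries the chain C4(=O)–C3(OMe)–C2(Ar), which is the pattern left when a linear poly-β-carbonyl ester closes by Claisen acylation of C4a onto C8a. The two oxygens this fold does not supply sit on the only two CH positions of the resulting phloroglucinol-type ring, which are its most nucleophilic carbons and need the same substituent, so they can be added late without a regiochemical question.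

## Retrosynthetic reasoning

**13 to 12.** The aryl C–O bonds at C6 and C8 are cut, giving dibromide 12. These are the two ring A oxygens that break the alternating pattern, and since both need the same group the exchange can be run on both at once. Cutting C5–O or C7–O would gain nothing, because those oxygens come with the carbon skeleton. The forward reaction must replace two flanked aryl bromides by methoxy groups under copper mediation without destroying the pyranone.

**12 to 11.** The O–CH3 bonds at O5 and O7 are cut, giving diphenol 11. The phenols are kept free until after halogenation because they are what makes ring A outpace ring B towards electrophiles. The forward double O-methylation must include the hydrogen-bonded 5-hydroxyl.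

**11 to 10.** The C6–Br and C8–Br bonds are cut, leading to 10. C6 and C8 are the only unsubstituted carbons of ring A and each lies ortho or para to every donor on that ring, so no directing device is needed. The forward step only has to stop after two equivalents so that ring B stays untouched.

**10 to 7, through 9 and 8.** Two bonds are cut. O1–C2 opens ring C to the 2-methoxy-1,3-diketone 9 on a 2,4,6-trihydroxyphenyl ring. C4a–C8a opens ring A in the retro-Claisen sense to the open-chain methyl 3,5,7,9-tetraoxo ester 8. The cut is placed at C4a–C8a and not at C4–C4a (acylation of a preformed oxygenated benzene) because the whole bicyclic core then folds from one acyclic chain in which each oxygen already sits on its carbon. The two hydroxyls ortho to the acyl group in 9 are equivalent, so ring C cannot close the wrong way. Ester 8 would not survive storage, so it is kept as its enol lactone, the 4-hydroxy-2-pyrone 7, which ties up chain carbons 1 to 5. The forward reaction must open the lactone, make Claisen closure win over aldol folding, and then cyclodehydrate.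

**7 to 4 and 5.** The bond between the aryl ketone carbon (future C2) and the methoxy-bearing carbon (future C3) is cut. This releases ring B as the commercial benzoate 5 and leaves ketone 4. In the polyanion 6 of ketone 4 the methoxy-bearing carbon is the last and most basic site to be deprotonated, and therefore the one that attacks an ester. A cut on the other side of that carbon would need an acyl donor with strongly acidic protons, which a carbanion would only deprotonate. The forward step must acylate the terminal carbon with a non-enolizable ester.

**4 to 1 and 2.** The bond between the exocyclic CH2 on pyrone C6 (future C4a) and the ketone carbon (future C4) is cut. Triacetic acid lactone 1 is already the masked triketide that supplies all six ring A carbons; ester 2 supplies C4 and C3 together with the C3 methoxy group. The forward step must acylate the methyl carbon of 1 and not C3 of the ring or an oxygen, which the dianion 3 secures.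

## Alternatives that were turned down

**Alternative 1:** carbonylative three-component assembly.
- **Disconnection:** C4a–C4, C3–C4 and O1–C2. C4 comes from carbon monoxide (A4), ring A from 2-iodo-3,4,5,6-tetramethoxyphenol (A2) and C2, C3 and ring B from 1-ethynyl-2,4-dimethoxybenzene (A3).
- **Forward key step:** PdCl2(PPh3)2 under A4 with diethylamine. Zerovalent palladium inserts into the C–I bond of A2, CO insertion and coupling with A3 follow, and 6-endo-dig addition of the phenol oxygen across the triple bond closes ring C to 5,6,7,8,2',4'-hexamethoxyflavone (A1).
- **For:** it is the most convergent plan, and ring A arrives with all four methoxy groups in place. On that point it is stronger than the chosen route, which needs a late halogenation and C–O exchange.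
- **Against:** a terminal alkyne delivers C3–H, so A1 lacks the C3 methoxy group. Hydroxylation at C3 and O-methylation would add two steps on an oxidation-prone substrate. A2 is not a catalog compound and its pentaoxygenated ring takes several steps to build. Its C–I bond is flanked by OH and OMe on a very electron-rich ring, which slows oxidative addition, and 5-exo-dig closure competes with the 6-endo mode.
- **Comparison:** the chosen route carries the C3 methoxy group from the start inside ester 2, begins with three catalog compounds and reaches 13 in six steps. It pays for this with the late C6/C8 oxygenation.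

**Alternative 2:** Auwers ring expansion.
- **Disconnection:** O1–C2 of 3-hydroxy-5,6,7,8,2',4'-hexamethoxyflavone (A5), traced back to the dibromide (A7) of the benzylidene aurone (A6), which comes from 4,5,6,7-tetramethoxybenzofuran-3(2H)-one (A8).
- **Forward key step:** KOH on A7. Hydroxide adds at the carbon that bears both the ring oxygen and a bromine, the five-membered ring opens at its C–O bond, and the freed phenoxide displaces the benzylic bromide to form the six-membered ring as A5. One O-methylation would finish.
- **For:** the C3 oxygen is created by the rearrangement, and ring A is fully oxygenated from the start. It equals the chosen route on C3 and is stronger on C6/C8.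
- **Against:** A8 is again a pentaoxygenated benzene that needs several steps. Bromine must add to the exocyclic double bond of A6 while the 2,4-dimethoxyphenyl ring, the most nucleophilic site of that molecule, invites nuclear bromination. In A7 the benzylic bromide sits ortho and para to methoxy groups, so ionization to a quinone-methide-like cation, followed by loss of HBr or solvolysis, can outrun the ring expansion.
- **Comparison:** the chosen route brominates at a stage where the free-phenol ring A is by far the most nucleophilic site, and it needs no pre-oxygenated aromatic building block.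

**Alternative 3:** squarate-based ring expansion.
- **Disconnection:** C8–C8a and, one step earlier, C4a–C5. Carbons C5 to C8 with their four oxygens come from dimethyl squarate (A11). Halogen–metal exchange on 5-bromo-2-(2,4-dimethoxyphenyl)-3-methoxy-4H-pyran-4-one (A12) and 1,2-addition to A11 would give the 4-hydroxy-4-(pyranon-5-yl)-2,3-dimethoxycyclobutenone (A10).
- **Forward key step:** heating A10. Conrotatory 4π opening of the four-membered ring unmasks a ketene carbon that bonds to pyranone C6 in a six-electron closure. Tautomerization gives 5,8-dihydroxy-3,6,7,2',4'-pentamethoxyflavone (A9), and double O-methylation would complete the target.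
- **For:** all four ring A oxygens are delivered at once, with no regiochemical question and no reagent in the key step. This is clearly stronger than the late double methoxylation of the chosen route.
- **Against:** A12 must itself be assembled over several steps. A metalated 4-pyranone is a fragile nucleophile on a ring that opens easily. A9 is an electron-rich para-hydroquinone that oxidizes readily to the quinone before it can be methylated.
- **Comparison:** the sequence is longer overall. The chosen route offers the full carbon skeleton in three steps from catalog materials, with the risk concentrated in one step of a known type.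

Key step: step 3

## Route

Step 1
Reactants: 1 4-hydroxy-6-methyl-2H-pyran-2-one (triacetic acid lactone); 2 methyl methoxyacetate
Product: 4 4-hydroxy-6-(3-methoxy-2-oxopropyl)-2H-pyran-2-one, via dilithium dianion of the pyrone 3 (not isolated)
Conditions: LDA (2.05 equiv per 1), THF, −78 → −20 °C; then 2 (0.5 equiv per 1), −78 → 0 °C; aq. HCl
Reagents that add atoms: none
Why: Two equivalents of lithium amide remove the hydroxyl proton and then a proton of the 6-methyl group, and dianion 3 reacts at its more basic exocyclic carbon with the activated α-alkoxy ester in a Claisen-type acylation. The β-keto pyrone formed is deprotonated at once by a second equivalent of 3, which protects it from further addition; this is why 1 is used in twofold excess and the surplus recovered.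

Step 2
Reactants: 4 4-hydroxy-6-(3-methoxy-2-oxopropyl)-2H-pyran-2-one; 5 methyl 2,4-dimethoxybenzoate
Product: 7 6-[(3E)-4-(2,4-dimethoxyphenyl)-4-hydroxy-3-methoxy-2-oxobut-3-en-1-yl]-4-hydroxy-2H-pyran-2-one (hydrogen-bonded enol of the 2-methoxy-1,3-diketone), via trilithium trianion of the ketone 6 (not isolated)
Conditions: LDA (3.1 equiv per 4), THF, −78 → −20 °C; then 5 (0.5 equiv per 4), −20 → 0 °C; aq. HCl to pH 2
Reagents that add atoms: none
Why: Three equivalents of base give trianion 6 (pyrone oxide, the doubly activated CH, and last the CH2OMe carbon α' to the ketone); as with dianions of 1,3-dicarbonyl compounds, the last-formed and most basic carbanion is the one acylated, so the non-enolizable benzoate 5 aroylates the methoxy-bearing terminus (Claisen-type terminal acylation of a polyanion). The ortho-methoxy group of 5 can coordinate lithium and assist acyl transfer, and the acidic diketone produced is neutralized by the excess trianion, which is why 4 is used in twofold excess.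

Step 3
Reactants: 7 6-[(3E)-4-(2,4-dimethoxyphenyl)-4-hydroxy-3-methoxy-2-oxobut-3-en-1-yl]-4-hydroxy-2H-pyran-2-one
Product: 10 5,7-dihydroxy-3,2',4'-trimethoxyflavone, via open-chain tetraketo methyl ester 8 (not isolated), via acylphloroglucinol diketone 9 (not isolated)
Conditions: Mg(OMe)2 (8 equiv), anhydrous MeOH, reflux, under argon; aq. HCl quench; then crude material in AcOH, cat. H2SO4, 100 °C
Reagents that add atoms: none
Why: Methoxide from Mg(OMe)2 adds to the lactone carbonyl of 7 and opens the 4-hydroxy-2-pyrone to methyl ester 8, which is held as magnesium chelates of its β-dicarbonyl units. The carbon between the C5 and C7 carbonyls of 8 (the former side-chain CH2, C4a of the flavone) then attacks the ester carbon (C8a) in a Claisen condensation of the Dieckmann type, a 6-exo-trig closure that expels methoxide; enolization of the cyclohexanetrione to the aromatic 2,4,6-trihydroxyphenyl ketone 9 makes this closure irreversible and forms ring A. The closest known reaction type is the magnesium methoxide-induced Claisen cyclization of 6-(2-oxoalkyl)-4-hydroxy-2-pyrones to acylphloroglucinols, the laboratory counterpart of the chalcone synthase fold. In the acid stage an ortho hydroxyl of 9 adds to the aryl ketone carbon (C2) in a 6-exo-trig hemiketalization and loss of water gives the pyranone, as in the cyclodehydration of Baker–Venkataraman diketones; this forms O1–C2 and ring C. No stereocenter is created, and the enolizable methoxy-bearing carbon of 8 and 9 ends as the sp2 carbon C3. The selectivity needed is Claisen closure over aldol folding of the chain (ester α-carbon onto the C7 ketone): the divalent magnesium ion binds the ketone carbonyls as chelated enolates, which makes them poor aldol acceptors and leaves the ester as the free electrophile, and anhydrous methanol prevents ester hydrolysis, which would switch the chain to the aldol mode. The same chelation keeps the 2-methoxy-1,3-diketone as its enolate and so protects it from retro-Claisen cleavage by methoxide. Because the two ortho hydroxyls of 9 are related by symmetry, ring C can close in only one way.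

Step 4
Reactants: 10 5,7-dihydroxy-3,2',4'-trimethoxyflavone
Product: 11 6,8-dibromo-5,7-dihydroxy-3,2',4'-trimethoxyflavone
Conditions: NBS (2.0 equiv), THF, −20 → 0 °C
Reagents that add atoms: N-bromosuccinimide, O=C1CCC(=O)N1Br
Why: Electrophilic aromatic bromination: C6 and C8 are the only CH positions of ring A and each lies ortho or para to two free hydroxyls and the ring oxygen, so they should react far faster than C3' or C5' of ring B, whose donors are only methyl ethers and which is deactivated by the attached pyranone. Exactly two equivalents at low temperature are meant to keep ring B untouched.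

Step 5
Reactants: 11 6,8-dibromo-5,7-dihydroxy-3,2',4'-trimethoxyflavone
Product: 12 6,8-dibromo-3,5,7,2',4'-pentamethoxyflavone
Conditions: Me2SO4 (excess), K2CO3, acetone, reflux
Reagents that add atoms: dimethyl sulfate, COS(=O)(=O)OC
Why: Williamson O-methylation of both phenols; the bromines acidify the 7-hydroxyl, and the hydrogen-bonded 5-hydroxyl is alkylated under prolonged reflux with excess reagent, the usual way to methylate chelated 5-hydroxyflavones.

Step 6
Reactants: 12 6,8-dibromo-3,5,7,2',4'-pentamethoxyflavone
Product: 13 3,5,6,7,8,2',4'-heptamethoxyflavone (target)
Conditions: NaOMe (excess, 25% in MeOH), CuBr (40 mol %), DMF, 110 °C; dilute HCl work-up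
Reagents that add atoms: sodium methoxide, [Na+].[O-]C
Why: Ullmann-type exchange of aryl bromide for methoxide catalysed by monovalent copper, a reaction type established for bromides flanked by oxygen substituents (5-bromovanillin to syringaldehyde) and for bromoflavones. Both bromides receive the same nucleophile, so no selectivity is needed, and the acidic work-up recloses any pyranone opened reversibly by methoxide.

## Compound list

1 | 4-hydroxy-6-methyl-2H-pyran-2-one (triacetic acid lactone) | Cc1cc(O)cc(=O)o1 | starting material
2 | methyl methoxyacetate | COCC(=O)OC | starting material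
3 | dilithium dianion of 1 (oxide at O4, carbanion at the 6-methyl carbon) | [Li+].[Li+].[CH2-]c1cc([O-])cc(=O)o1 | intermediate (not isolated)
4 | 4-hydroxy-6-(3-methoxy-2-oxopropyl)-2H-pyran-2-one | COCC(=O)Cc1cc(O)cc(=O)o1 | intermediate
5 | methyl 2,4-dimethoxybenzoate | COC(=O)c1ccc(OC)cc1OC | starting material
6 | trilithium trianion of 4 (oxide at O4, carbanions at both carbons α to the ketone) | [Li+].[Li+].[Li+].CO[CH-]C(=O)[CH-]c1cc([O-])cc(=O)o1 | intermediate (not isolated)
7 | 6-[(3E)-4-(2,4-dimethoxyphenyl)-4-hydroxy-3-methoxy-2-oxobut-3-en-1-yl]-4-hydroxy-2H-pyran-2-one | COc1ccc(/C(O)=C(\OC)C(=O)Cc2cc(O)cc(=O)o2)c(OC)c1 | intermediate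
8 | methyl 9-(2,4-dimethoxyphenyl)-8-methoxy-3,5,7,9-tetraoxononanoate (enolizable C8, no defined configuration) | COC(=O)CC(=O)CC(=O)CC(=O)C(OC)C(=O)c1ccc(OC)cc1OC | intermediate (not isolated)
9 | 1-(2,4-dimethoxyphenyl)-2-methoxy-3-(2,4,6-trihydroxyphenyl)propane-1,3-dione (enolizable C2, no defined configuration) | COc1ccc(C(=O)C(OC)C(=O)c2c(O)cc(O)cc2O)c(OC)c1 | intermediate (not isolated)
10 | 5,7-dihydroxy-3,2',4'-trimethoxyflavone | COc1ccc(-c2oc3cc(O)cc(O)c3c(=O)c2OC)c(OC)c1 | intermediate
11 | 6,8-dibromo-5,7-dihydroxy-3,2',4'-trimethoxyflavone | COc1ccc(-c2oc3c(Br)c(O)c(Br)c(O)c3c(=O)c2OC)c(OC)c1 | intermediate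
12 | 6,8-dibromo-3,5,7,2',4'-pentamethoxyflavone | COc1ccc(-c2oc3c(Br)c(OC)c(Br)c(OC)c3c(=O)c2OC)c(OC)c1 | intermediate
13 | 3,5,6,7,8,2',4'-heptamethoxyflavone | COc1ccc(-c2oc3c(OC)c(OC)c(OC)c(OC)c3c(=O)c2OC)c(OC)c1 | target

## Step count and risk

Total step count: 6. Longest linear sequence: 6 steps (1 to 13); the route is fully linear, with 2 and 5 entering as reagent-like building blocks.

**Step 3 (key step).**
- What may go wrong: after lactone opening the chain may fold by aldol addition instead of Claisen closure. Methoxide may also cleave the 2-methoxy-1,3-diketone by retro-Claisen attack if chelation is incomplete, or the pyrone anion may resist opening, so that the material decomposes on long heating.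
- Fallback: it sets out from benzoate 5 and returns at 10. Saponification of 5 (NaOH, aqueous MeOH) gives 2,4-dimethoxybenzoic acid F1, and DCC (0.5 equiv, CH2Cl2) converts this into 2,4-dimethoxybenzoic anhydride F2. Hoesch acylation of phloroglucinol with methoxyacetonitrile (ZnCl2, HCl gas, Et2O; then hot water) gives 2-methoxy-1-(2,4,6-trihydroxyphenyl)ethanone F3. Heating F3 with F2 and triethylamine at about 160 °C (Allan–Robinson condensation), then hydrolysing the aroyl esters on the phenols with KOH in aqueous ethanol, should give 10. Ring A is then bought and not folded, but steps 4 to 6 are unchanged.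

**Step 2.**
- What may go wrong: acyl transfer to the electron-rich, ortho-substituted ester may be slow, so that proton exchange and decay of the trianion take over. The third deprotonation at the methoxy-bearing carbon may also be incomplete.
- Fallback: it sets out from 4 (through trianion 6) and returns at 7. Trianion 6 is quenched at −78 °C with 2,4-dimethoxybenzaldehyde, a far better electrophile whose alkoxide adduct consumes no further base. This gives 6-[4-(2,4-dimethoxyphenyl)-4-hydroxy-3-methoxy-2-oxobutyl]-4-hydroxy-2H-pyran-2-one F4 as a mixture of diastereomers. Oxidation of the benzylic alcohol with Dess–Martin periodinane (CH2Cl2, NaHCO3) then gives 7, and both stereocenters of F4 disappear.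

**Step 1.**
- What may go wrong: proton transfer from the α-CH2 of ester 2 to the dianion would quench the nucleophile and start self-condensation of the ester.
- Fallback: it sets out from 1 (through dianion 3) and returns at 4. Aldol addition of 3 to freshly distilled methoxyacetaldehyde (THF, −78 °C) gives racemic 4-hydroxy-6-(2-hydroxy-3-methoxypropyl)-2H-pyran-2-one F5. Oxidation of the secondary alcohol (Dess–Martin periodinane, CH2Cl2) gives 4.

**Step 6.**
- What may go wrong: reductive loss of bromine may compete with substitution, and the second exchange at a position flanked on both sides may stall. Methoxide may attack C2 of the pyranone or demethylate O5 at the temperature needed.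
- Fallback: it avoids aryl C–O coupling, sets out from 10 and returns at 13. Duff formylation (hexamethylenetetramine, TFA, 90 °C; aq. HCl) at the two free ring A positions gives 5,7-dihydroxy-3,2',4'-trimethoxyflavone-6,8-dicarbaldehyde F6. O-methylation (Me2SO4, K2CO3, acetone) gives 3,5,7,2',4'-pentamethoxyflavone-6,8-dicarbaldehyde F7. Baeyer–Villiger oxidation (mCPBA, CH2Cl2, NaHCO3), favoured by the two ortho methoxy groups on each formyl-bearing carbon, gives 3,5,7,2',4'-pentamethoxyflavone-6,8-diyl diformate F8. Methanolysis (K2CO3, MeOH) releases 6,8-dihydroxy-3,5,7,2',4'-pentamethoxyflavone F9, and a final methylation (Me2SO4, K2CO3) gives 13.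

**Step 4.**
- What may go wrong: bromination may spill over to C5' of ring B once ring A is filled, or stop unevenly after one bromine.
- Fallback: it sets out from 10 and returns at 13. Iodination through the phenoxide (I2, NaHCO3, aqueous THF, 0 °C → rt) uses an electrophile too weak to touch aryl methyl ethers and gives 5,7-dihydroxy-6,8-diiodo-3,2',4'-trimethoxyflavone F10. Methylation (Me2SO4, K2CO3, acetone) gives 6,8-diiodo-3,5,7,2',4'-pentamethoxyflavone F11. The methoxylation of step 6 (NaOMe, CuBr, DMF), now on the more reactive iodides, gives 13.

## Further compounds

F1 | step 3 | 2,4-dimethoxybenzoic acid | COc1ccc(C(=O)O)c(OC)c1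
F2 | step 3 | 2,4-dimethoxybenzoic anhydride | COc1ccc(C(=O)OC(=O)c2ccc(OC)cc2OC)c(OC)c1
F3 | step 3 | 2-methoxy-1-(2,4,6-trihydroxyphenyl)ethanone | COCC(=O)c1c(O)cc(O)cc1O
F4 | step 2 | 6-[4-(2,4-dimethoxyphenyl)-4-hydroxy-3-methoxy-2-oxobutyl]-4-hydroxy-2H-pyran-2-one (mixture of racemic diastereomers) | COc1ccc(C(O)C(OC)C(=O)Cc2cc(O)cc(=O)o2)c(OC)c1
F5 | step 1 | 4-hydroxy-6-(2-hydroxy-3-methoxypropyl)-2H-pyran-2-one (racemic) | COCC(O)Cc1cc(O)cc(=O)o1
F6 | step 6 | 5,7-dihydroxy-3,2',4'-trimethoxyflavone-6,8-dicarbaldehyde | COc1ccc(-c2oc3c(C=O)c(O)c(C=O)c(O)c3c(=O)c2OC)c(OC)c1
F7 | step 6 | 3,5,7,2',4'-pentamethoxyflavone-6,8-dicarbaldehyde | COc1ccc(-c2oc3c(C=O)c(OC)c(C=O)c(OC)c3c(=O)c2OC)c(OC)c1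
F8 | step 6 | 3,5,7,2',4'-pentamethoxyflavone-6,8-diyl diformate | COc1ccc(-c2oc3c(OC=O)c(OC)c(OC=O)c(OC)c3c(=O)c2OC)c(OC)c1
F9 | step 6 | 6,8-dihydroxy-3,5,7,2',4'-pentamethoxyflavone | COc1ccc(-c2oc3c(O)c(OC)c(O)c(OC)c3c(=O)c2OC)c(OC)c1
F10 | step 4 | 5,7-dihydroxy-6,8-diiodo-3,2',4'-trimethoxyflavone | COc1ccc(-c2oc3c(I)c(O)c(I)c(O)c3c(=O)c2OC)c(OC)c1
F11 | step 4 | 6,8-diiodo-3,5,7,2',4'-pentamethoxyflavone | COc1ccc(-c2oc3c(I)c(OC)c(I)c(OC)c3c(=O)c2OC)c(OC)c1
A1 | alternative 1 | 5,6,7,8,2',4'-hexamethoxyflavone | COc1ccc(-c2cc(=O)c3c(OC)c(OC)c(OC)c(OC)c3o2)c(OC)c1
A2 | alternative 1 | 2-iodo-3,4,5,6-tetramethoxyphenol | COc1c(O)c(I)c(OC)c(OC)c1OC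
A3 | alternative 1 | 1-ethynyl-2,4-dimethoxybenzene | COc1ccc(C#C)c(OC)c1
A4 | alternative 1 | carbon monoxide | [C-]#[O+]
A5 | alternative 2 | 3-hydroxy-5,6,7,8,2',4'-hexamethoxyflavone | COc1ccc(-c2oc3c(OC)c(OC)c(OC)c(OC)c3c(=O)c2O)c(OC)c1
A6 | alternative 2 | (Z)-2-(2,4-dimethoxybenzylidene)-4,5,6,7-tetramethoxy-1-benzofuran-3(2H)-one | COc1ccc(/C=C2\Oc3c(OC)c(OC)c(OC)c(OC)c3C2=O)c(OC)c1
A7 | alternative 2 | 2-bromo-2-[bromo(2,4-dimethoxyphenyl)methyl]-4,5,6,7-tetramethoxy-1-benzofuran-3(2H)-one (racemic anti adduct, one enantiomer drawn) | COc1ccc([C@H](Br)[C@@]2(Br)Oc3c(OC)c(OC)c(OC)c(OC)c3C2=O)c(OC)c1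
A8 | alternative 2 | 4,5,6,7-tetramethoxy-1-benzofuran-3(2H)-one | O=C1COc2c(OC)c(OC)c(OC)c(OC)c12
A9 | alternative 3 | 5,8-dihydroxy-3,6,7,2',4'-pentamethoxyflavone | COc1ccc(-c2oc3c(O)c(OC)c(OC)c(O)c3c(=O)c2OC)c(OC)c1
A10 | alternative 3 | 4-[6-(2,4-dimethoxyphenyl)-5-methoxy-4-oxo-4H-pyran-3-yl]-4-hydroxy-2,3-dimethoxycyclobut-2-en-1-one (racemic) | COc1ccc(-c2occ(C3(O)C(OC)=C(OC)C3=O)c(=O)c2OC)c(OC)c1
A11 | alternative 3 | dimethyl squarate (3,4-dimethoxycyclobut-3-ene-1,2-dione) | COC1=C(OC)C(=O)C1=O
A12 | alternative 3 | 5-bromo-2-(2,4-dimethoxyphenyl)-3-methoxy-4H-pyran-4-one | COc1ccc(-c2occ(Br)c(=O)c2OC)c(OC)c1
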